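The disconnection is the C3=C4 double bond of a 4-silyloxy-2H-chromene. It exploits the fact that ring C carries no substituent at C3, which sits between the oxygenated stereocentre C2 and the carbonyl carbon C4. A vinyl group attached to C2 and an enol-silylated acetyl group attached to C4a of ring A can therefore be joined by ring-closing metathesis, which creates the C3–C4 bond and ring C at once without touching the (S)-configured C2. The metathesis substrate is a ring A aryl ether of an (S)-1-arylallyl alcohol, obtained by iridium-catalysed branched allylic etherification, with the ortho acetyl group converted into its TBS enol ether.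

Key step: step 9

Assumption: with [Ir(cod)Cl]2, the (Sa,S,S)-phosphoramidite L, (Sa,S,S)-N,N-bis(1-phenylethyl)dinaphtho[2,1-d:1′,2′-f][1,3,2]dioxaphosphepin-4-amine, is taken to give the (S)-1-arylallyl aryl ether from an (E)-cinnamyl carbonate; should the sense prove opposite, the (Ra,R,R)-ligand is used in the same way.

Step 1
Reactants: 1 2,4,6-trihydroxyacetophenone; 2 1-bromo-3-methylbut-2-ene (prenyl bromide)
Product: 3 1-[2,4,6-trihydroxy-3-(3-methylbut-2-enyl)phenyl]ethanone
Conditions: DBU (1.0 equiv), 2 (1.0 equiv), THF, 0 °C → rt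
Reagents that add atoms: none
Why: Nuclear C-prenylation of a phloroglucinol-type phenoxide, in which the DBU salt of 1 is alkylated at the electron-rich ring carbon and one equivalent of bromide limits a second alkylation.

Step 2
Reactants: 3 1-[2,4,6-trihydroxy-3-(3-methylbut-2-enyl)phenyl]ethanone
Product: 4 1-[2-hydroxy-4,6-bis(methoxymethoxy)-3-(3-methylbut-2-enyl)phenyl]ethanone
Conditions: MOMCl (2.2 equiv), i-Pr2NEt (2.5 equiv), CH2Cl2, 0 °C → rt
Reagents that add atoms: chloromethyl methyl ether (MOMCl), COCCl
Why: Williamson-type acetalisation (MOM protection) should take the 4-OH and the unhindered 6-OH, whereas the 2-OH, wedged between acetyl and prenyl and hydrogen-bonded to the carbonyl, should stay free.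

Step 3
Reactants: 5 3-bromo-4-methoxybenzaldehyde; 6 4-bromo-2-methylbut-1-ene
Product: 8 4-methoxy-3-(3-methylbut-3-enyl)benzaldehyde, via alkylzinc bromide 7 (not isolated)
Conditions: 6, Zn dust (activated with BrCH2CH2Br, Me3SiCl), LiCl, THF, 50 °C; then 5, Pd(OAc)2 (2 mol%), SPhos (4 mol%), THF, rt
Reagents that add atoms: none
Why: Negishi cross-coupling, in which the primary alkylzinc bromide formed by LiCl-assisted zinc insertion tolerates the aldehyde and couples with the aryl bromide under Pd(OAc)2/SPhos faster than β-hydride elimination.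

Step 4
Reactants: 8 4-methoxy-3-(3-methylbut-3-enyl)benzaldehyde
Product: 9 ethyl (2E)-3-[4-methoxy-3-(3-methylbut-3-enyl)phenyl]prop-2-enoate
Conditions: Ph3P=CHCO2Et (1.2 equiv), toluene, 80 °C
Reagents that add atoms: ethyl (triphenyl-λ5-phosphanylidene)acetate, CCOC(=O)C=P(c1ccccc1)(c1ccccc1)c1ccccc1
Why: Wittig olefination of an aromatic aldehyde with a stabilised ylide, which should give the (E)-cinnamate.

Step 5
Reactants: 9 ethyl (2E)-3-[4-methoxy-3-(3-methylbut-3-enyl)phenyl]prop-2-enoate
Product: 10 (2E)-3-[4-methoxy-3-(3-methylbut-3-enyl)phenyl]prop-2-en-1-ol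
Conditions: i-Bu2AlH (2.3 equiv), CH2Cl2, −78 °C; aq KNaC4H4O6 work-up
Reagents that add atoms: none
Why: 1,2-Reduction of the α,β-unsaturated ester by i-Bu2AlH to the allylic alcohol, with the isolated 1,1-disubstituted alkene and the aryl ether inert.

Step 6
Reactants: 10 (2E)-3-[4-methoxy-3-(3-methylbut-3-enyl)phenyl]prop-2-en-1-ol
Product: 11 methyl (2E)-3-[4-methoxy-3-(3-methylbut-3-enyl)phenyl]prop-2-enyl carbonate
Conditions: ClCO2Me (1.5 equiv), pyridine, CH2Cl2, 0 °C
Reagents that add atoms: methyl chloroformate, COC(=O)Cl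
Why: O-Acylation of the primary allylic alcohol with a chloroformate installs the carbonate leaving group needed for the allylic substitution.

Step 7
Reactants: 4 1-[2-hydroxy-4,6-bis(methoxymethoxy)-3-(3-methylbut-2-enyl)phenyl]ethanone; 11 methyl (2E)-3-[4-methoxy-3-(3-methylbut-3-enyl)phenyl]prop-2-enyl carbonate
Product: 13 1-[2-({(1S)-1-[4-methoxy-3-(3-methylbut-3-enyl)phenyl]prop-2-enyl}oxy)-4,6-bis(methoxymethoxy)-3-(3-methylbut-2-enyl)phenyl]ethanone, via sodium aryloxide 12 (not isolated)
Conditions: 4 (1.3 equiv), NaH (1.3 equiv), THF, 0 °C; then 11, [Ir(cod)Cl]2 (2 mol%), (Sa,S,S)-L (4 mol%, pre-activated with n-PrNH2 at 50 °C, volatiles removed), THF, rt → 40 °C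
Reagents that add atoms: none
Why: Iridium-catalysed asymmetric allylic etherification of a phenoxide, in which the cyclometalated iridium phosphoramidite ionises carbonate 11 to a π-allyl complex, aryloxide 12 attacks the aryl-bearing terminus (branched selectivity), and the (Sa,S,S)-ligand dictates the face so that the new ether carbon, the future C2, is (S).

Step 8
Reactants: 13 1-[2-({(1S)-1-[4-methoxy-3-(3-methylbut-3-enyl)phenyl]prop-2-enyl}oxy)-4,6-bis(methoxymethoxy)-3-(3-methylbut-2-enyl)phenyl]ethanone
Product: 14 tert-butyl({1-[2-({(1S)-1-[4-methoxy-3-(3-methylbut-3-enyl)phenyl]prop-2-enyl}oxy)-4,6-bis(methoxymethoxy)-3-(3-methylbut-2-enyl)phenyl]ethenyl}oxy)dimethylsilane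
Conditions: TBSOTf (1.3 equiv), Et3N (3 equiv), CH2Cl2, −20 → 0 °C; chromatography on Et3N-deactivated silica
Reagents that add atoms: tert-butyldimethylsilyl trifluoromethanesulfonate (TBSOTf), CC(C)(C)[Si](C)(C)OS(=O)(=O)C(F)(F)F
Why: Soft enolisation and O-silylation of the methyl ketone, its only enolisable position, with excess amine keeping the medium basic so that the ionisable allylic benzylic ether and the MOM acetals persist and the stereocentre is not involved.

Step 9
Reactants: 14 tert-butyl({1-[2-({(1S)-1-[4-methoxy-3-(3-methylbut-3-enyl)phenyl]prop-2-enyl}oxy)-4,6-bis(methoxymethoxy)-3-(3-methylbut-2-enyl)phenyl]ethenyl}oxy)dimethylsilane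
Product: 15 tert-butyl{[(2S)-5,7-bis(methoxymethoxy)-2-[4-methoxy-3-(3-methylbut-3-enyl)phenyl]-8-(3-methylbut-2-enyl)-2H-chromen-4-yl]oxy}dimethylsilane
Conditions: Hoveyda–Grubbs second-generation catalyst RuCl2(H2IMes)(=CH-C6H4-2-O-i-Pr) (5–10 mol%), toluene (0.005 M), 60 °C, Ar sparge
Reagents that add atoms: none
Why: This is a ring-closing metathesis of a silyl enol ether with a terminal alkene, a known route to cyclic enol ethers: the ruthenium carbene exchanges onto the vinyl group on the ether carbon, the only monosubstituted alkene, and the new alkylidene adds [2+2] across the neighbouring CH2=C(OTBS)Ar unit with ruthenium on the CH2 end, after which cycloreversion releases ruthenium methylidene (ethylene overall) and leaves the C3=C4 enol ether. Ring C closes as a six-membered 2H-chromene with both alkene carbons inside the ring, the two partners being held ortho to each other on ring A through O1 and C4a. No stereocentre is formed; C2, set in step 7, stays sp3 and is retained, and fresh catalyst with a short reaction time keeps ruthenium hydride-mediated allylic isomerisation away from it. The selectivity needed is six-membered closure onto the enol ether in preference to seven-membered closure onto the C8 prenyl alkene (loss of isobutene) and to intermolecular metathesis. The shorter tether, the exposed CH2 terminus of the 1,1-disubstituted enol ether compared with the trisubstituted prenyl alkene, and high dilution should secure it, while the 1,1-disubstituted side chain on ring B cannot reach the alkylidene without building a strained meta-bridged ring.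

Step 10
Reactants: 15 tert-butyl{[(2S)-5,7-bis(methoxymethoxy)-2-[4-methoxy-3-(3-methylbut-3-enyl)phenyl]-8-(3-methylbut-2-enyl)-2H-chromen-4-yl]oxy}dimethylsilane
Product: 17 (2S)-5,7-dihydroxy-2-[4-methoxy-3-(3-methylbut-3-enyl)phenyl]-8-(3-methylbut-2-enyl)-2,3-dihydro-4H-chromen-4-one (CNP0286775.1), via bis-MOM flavanone 16 (not isolated)
Conditions: 3 M aq HCl, MeOH–THF, 0 → 40 °C; NaHCO3 quench
Reagents that add atoms: none
Why: Acid-catalysed hydrolysis of the silyl enol ether (protonation at C3, then loss of silicon) followed by acetal solvolysis of both MOM ethers, a deprotection routinely used on prenylated flavonoids, with C2 not involved so that the (S) configuration should be retained.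

Compound list
1 | 2,4,6-trihydroxyacetophenone | CC(=O)c1c(O)cc(O)cc1O | starting material
2 | 1-bromo-3-methylbut-2-ene (prenyl bromide) | CC(C)=CCBr | starting material
3 | 1-[2,4,6-trihydroxy-3-(3-methylbut-2-enyl)phenyl]ethanone | CC(=O)c1c(O)cc(O)c(CC=C(C)C)c1O | intermediate
4 | 1-[2-hydroxy-4,6-bis(methoxymethoxy)-3-(3-methylbut-2-enyl)phenyl]ethanone | CC(=O)c1c(OCOC)cc(OCOC)c(CC=C(C)C)c1O | intermediate
5 | 3-bromo-4-methoxybenzaldehyde | COc1ccc(C=O)cc1Br | starting material
6 | 4-bromo-2-methylbut-1-ene | C=C(C)CCBr | starting material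
7 | (3-methylbut-3-enyl)zinc bromide | C=C(C)CC[Zn]Br | intermediate
8 | 4-methoxy-3-(3-methylbut-3-enyl)benzaldehyde | COc1ccc(C=O)cc1CCC(C)=C | intermediate
9 | ethyl (2E)-3-[4-methoxy-3-(3-methylbut-3-enyl)phenyl]prop-2-enoate | CCOC(=O)/C=C/c1ccc(OC)c(CCC(C)=C)c1 | intermediate
10 | (2E)-3-[4-methoxy-3-(3-methylbut-3-enyl)phenyl]prop-2-en-1-ol | OC/C=C/c1ccc(OC)c(CCC(C)=C)c1 | intermediate
11 | methyl (2E)-3-[4-methoxy-3-(3-methylbut-3-enyl)phenyl]prop-2-enyl carbonate | COC(=O)OC/C=C/c1ccc(OC)c(CCC(C)=C)c1 | intermediate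
12 | sodium 2-acetyl-3,5-bis(methoxymethoxy)-6-(3-methylbut-2-enyl)phenolate | CC(=O)c1c(OCOC)cc(OCOC)c(CC=C(C)C)c1[O-].[Na+] | intermediate
13 | 1-[2-({(1S)-1-[4-methoxy-3-(3-methylbut-3-enyl)phenyl]prop-2-enyl}oxy)-4,6-bis(methoxymethoxy)-3-(3-methylbut-2-enyl)phenyl]ethanone | CC(=O)c1c(OCOC)cc(OCOC)c(CC=C(C)C)c1O[C@@H](C=C)c1ccc(OC)c(CCC(C)=C)c1 | intermediate
14 | tert-butyl({1-[2-({(1S)-1-[4-methoxy-3-(3-methylbut-3-enyl)phenyl]prop-2-enyl}oxy)-4,6-bis(methoxymethoxy)-3-(3-methylbut-2-enyl)phenyl]ethenyl}oxy)dimethylsilane | C=C(O[Si](C)(C)C(C)(C)C)c1c(OCOC)cc(OCOC)c(CC=C(C)C)c1O[C@@H](C=C)c1ccc(OC)c(CCC(C)=C)c1 | intermediate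
15 | tert-butyl{[(2S)-5,7-bis(methoxymethoxy)-2-[4-methoxy-3-(3-methylbut-3-enyl)phenyl]-8-(3-methylbut-2-enyl)-2H-chromen-4-yl]oxy}dimethylsilane | C=C(C)CCc1cc([C@@H]2C=C(O[Si](C)(C)C(C)(C)C)c3c(OCOC)cc(OCOC)c(CC=C(C)C)c3O2)ccc1OC | intermediate
16 | (2S)-5,7-bis(methoxymethoxy)-2-[4-methoxy-3-(3-methylbut-3-enyl)phenyl]-8-(3-methylbut-2-enyl)-2,3-dihydro-4H-chromen-4-one | C=C(C)CCc1cc([C@@H]2CC(=O)c3c(OCOC)cc(OCOC)c(CC=C(C)C)c3O2)ccc1OC | intermediate
17 | (2S)-5,7-dihydroxy-2-[4-methoxy-3-(3-methylbut-3-enyl)phenyl]-8-(3-methylbut-2-enyl)-2,3-dihydro-4H-chromen-4-one | C=C(C)CCc1cc([C@@H]2CC(=O)c3c(O)cc(O)c(CC=C(C)C)c3O2)ccc1OC | target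

Total step count: 10. Longest linear sequence: 8 steps (steps 3 to 10, starting from 5 and 6).

Steps most likely to fail

Step 9. The alkylidene formed at the vinyl group may close the seven-membered ring onto the C8 prenyl alkene with loss of isobutene, or the catalyst may stall at the hindered, electron-rich enol ether. The fallback abandons metathesis and builds ring C by the chalcone route. It sets out from 4 and 8: Claisen–Schmidt condensation (KOH, EtOH–H2O, rt) should give (2E)-1-[2-hydroxy-4,6-bis(methoxymethoxy)-3-(3-methylbut-2-enyl)phenyl]-3-[4-methoxy-3-(3-methylbut-3-enyl)phenyl]prop-2-en-1-one F1. Intramolecular oxa-Michael addition (NaOAc, EtOH, reflux) should then give racemic 5,7-bis(methoxymethoxy)-2-[4-methoxy-3-(3-methylbut-3-enyl)phenyl]-8-(3-methylbut-2-enyl)-2,3-dihydro-4H-chromen-4-one F2. Preparative HPLC on a chiral stationary phase should deliver the (2S)-enantiomer, which is compound 16; the (2R)-enantiomer can be re-equilibrated through the chalcone with base and recycled. The fallback returns to the route at 16, which is then carried through the acid treatment of step 10.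

Step 7. Attack of the doubly ortho-substituted, chelated aryloxide may be sluggish, and the product ether may re-ionise at iridium, which would erode the enantiomeric purity and let the material drift to the linear isomer. The fallback forms the same C–O bond by stereospecific displacement. It sets out from 8: addition of CH2=CHMgBr (THF, −78 °C) should give racemic 1-[4-methoxy-3-(3-methylbut-3-enyl)phenyl]prop-2-en-1-ol F3. Lipase-catalysed kinetic resolution (Novozym 435, vinyl acetate, hexane, rt) should acetylate the (R)-enantiomer to (1R)-1-[4-methoxy-3-(3-methylbut-3-enyl)phenyl]prop-2-enyl acetate F4, leaving the (S)-enantiomer of F3 behind. Methanolysis (K2CO3, MeOH, 0 °C) should give (1R)-1-[4-methoxy-3-(3-methylbut-3-enyl)phenyl]prop-2-en-1-ol F5. Mitsunobu etherification of F5 with phenol 4 (PPh3, DIAD, toluene, −20 °C → rt) should proceed with inversion and return to the route at 13.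

Step 10. Under protic acid the liberated 7-OH may add across the prenyl alkene (chroman formation), the 1,1-disubstituted alkene may migrate or take up methanol, and ring C may open at C2–O1 with loss of configuration. The fallback separates the two unmasking events and avoids protic acid. It sets out from 15: fluoride buffered with acetic acid (TBAF, AcOH, THF, 0 °C) should cleave the enol ether, with C3 protonated before the enolate can expel the C8a phenoxide, and give 16, now isolated. Lewis-acid-mediated thiol exchange of the acetals in aprotic medium (ZnBr2, n-PrSH, CH2Cl2, 0 °C, short time) should then remove both MOM groups and return to the route at 17. This fallback makes no compound outside the compound list.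

Further compounds
F1 | step 9 | (2E)-1-[2-hydroxy-4,6-bis(methoxymethoxy)-3-(3-methylbut-2-enyl)phenyl]-3-[4-methoxy-3-(3-methylbut-3-enyl)phenyl]prop-2-en-1-one | O=C(/C=C/c1ccc(OC)c(CCC(C)=C)c1)c1c(OCOC)cc(OCOC)c(CC=C(C)C)c1O
F2 | step 9 | rac-5,7-bis(methoxymethoxy)-2-[4-methoxy-3-(3-methylbut-3-enyl)phenyl]-8-(3-methylbut-2-enyl)-2,3-dihydro-4H-chromen-4-one | C=C(C)CCc1cc(C2CC(=O)c3c(OCOC)cc(OCOC)c(CC=C(C)C)c3O2)ccc1OC
F3 | step 7 | rac-1-[4-methoxy-3-(3-methylbut-3-enyl)phenyl]prop-2-en-1-ol | C=CC(O)c1ccc(OC)c(CCC(C)=C)c1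
F4 | step 7 | (1R)-1-[4-methoxy-3-(3-methylbut-3-enyl)phenyl]prop-2-enyl acetate | CC(=O)O[C@H](C=C)c1ccc(OC)c(CCC(C)=C)c1
F5 | step 7 | (1R)-1-[4-methoxy-3-(3-methylbut-3-enyl)phenyl]prop-2-en-1-ol | O[C@H](C=C)c1ccc(OC)c(CCC(C)=C)c1
F0 | step 10 | none | none
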